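A closed flask keeps its count of catalyst, so if impurity holds a catalyst for good, that catalyst is one fewer turning substrate into product.

| flask | substrate | partner | capture agent | free catalyst | impurity | remark | time |
|---|---|---|---|---|---|---|---|
| Wednesday's | 13 mM | 13 mM | 0.26 mM | 0.64 mM | 53 µM | run made earlier |  |
| Thursday's | 13 mM | 13 mM | 0.26 mM | 0.64 mM | 130 µM | run made earlier |  |
| delta | 13 mM | 13.0 mM | 0.260 mM | 0.64 mM | 69 µM |  | 40 h |
| gamma | 13 mM | 13.0 mM | 0.260 mM | 0.64 mM | 210 µM |  | 40 h |

| run | time / h | product / % | substrate / % |
|---|---|---|---|
| Wednesday's | 2.50 | 7 | 90 |
| Wednesday's | 8.00 | 16 | 76 |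
| Wednesday's | 12.0 | 26 | 71 |
| Wednesday's | 20.0 | 43 | 54 |
| Thursday's | 2.50 | 6 | 90 |
| Thursday's | 8.00 | 14 | 83 |
| Thursday's | 12.0 | 24 | 72 |
| Thursday's | 20.0 | 37 | 64 |

(standard deviation of a reading: 2 percentage points)

- which of the two there is more of at the end, delta (trapped intermediate / product)
- which of the two there is more of at the end, gamma (trapped intermediate / product)
- how much product is there at the end, in percent of the substrate charged: delta
- how much product is there at the end, in percent of the substrate charged: gamma

Wednesday's and Thursday's runs share every charge but impurity, so they test that count. Suppose each impurity takes one free catalyst. Then the working catalyst W = [free catalyst] − [impurity] is 0.587 mM on Wednesday and 0.510 mM on Thursday, a ratio of 0.869. The product readings at 20.0 h stand in a ratio of 0.860, with a scatter of 2 percentage points on each reading.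

I now let the unreacted share fall as a pseudo-first-order decay with rate κW, so that it is exp(−κWt) at time t. The two last product readings then give κ = 0.0467 /mM/h, the first-order rate of making product per unit of working catalyst.

Delta has W = 0.571 mM and gamma 0.430 mM, so at 40 h I reckon 65.6 % product in delta and 55.2 % in gamma. At one per capture agent, trapped intermediate stays within 2.00 % of the substrate charged, so product is ahead in both.

The forecast also puts product ahead in both, but its numbers are higher than mine: 78 % for delta and 60 % for gamma. They lie between a straight line and a first-order curve: “Some late slowing is likely, so I expect values between these”.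

Delta gives 70.2 % of product and gamma 56.8 %, in percent of the substrate charged, with trapped intermediate at 0.118 % in delta and 0.0961 % in gamma.

    substrate + free catalyst → catalyst intermediate A (k = 200 /M/h)
    catalyst intermediate A ⇌ catalyst intermediate B (K = 0.340, k = 1.00 /h)
    partner + catalyst intermediate B → catalyst intermediate C (k = 1700 /M/h)
    catalyst intermediate C → free catalyst + product (k = 2.70 /h)
    free catalyst + impurity → spent catalyst (k = 14000 /M/h)
    catalyst intermediate C + capture agent → trapped intermediate (k = 18.0 /M/h)
    2 catalyst intermediate C ⇌ resting dimer (K = 1600 /M, k = 61.0 /M/h)

At 40.0 h spent catalyst stands at 10.8 % of the catalyst charged in delta and 32.8 % in gamma, with impurity at 0 % of its charge in delta and 0 % in gamma; impurity over free catalyst as charged is 10.8 % in delta and 32.8 % in gamma. A neighbour of delta with 0.26 mM of free catalyst has W = 0.191 mM, so κ gives 30.0 % product at 40 h, and that flask holds 27.9 %.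

The earlier runs and the new flask stem from a simulated flask for substances that don't exist; noise was put on by code.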